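1. Last C–C bond: Suzuki–Miyaura coupling across the central C–C single bond of the (E,E)-diene joins an (E)-iodovinyl bromo-oxane to an (E)-trisubstituted alkenyl boronate; fluoride then frees the tertiary alcohol.
2. Cyclohexane ring: bought as (S)-limonene. Epoxide hydrolysis gives the trans-diaxial 1,2-diol, SN2 bromide at C2 turns it into the cis-bromohydrin (Br equatorial, OH axial), and the isopropenyl group becomes methyl ketone, then boronate.
3. Oxane ring: bonds C2–C3 and C5–C6 are made together by a (4+3) cycloaddition of 2,5-dimethylfuran with a chiral 1-alkoxy-2-silyloxyallyl cation. The product is an 8-oxabicyclo[3.2.1]oct-6-en-3-one whose six-membered C–O–C ring is the oxane.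
4. Enabling feature: the unit C2–O1–C6 of the oxane links two fully substituted carbons that each carry a methyl group, and the first diene carbon on C2 lies cis (1,3 across O1) to one methyl on C6. These two carbons can therefore be tied as a CH=CH bridge, and O1, C2, C6 plus that bridge are 2,5-dimethylfuran.
5. After the key step, ozonolysis cuts the temporary seven-membered ring, the activating C4 oxygen and the oxygen of the C6 arm leave together by radical deoxygenation, and the C5–O bond becomes C5–Br with inversion. Ring order: cyclohexane (chiral pool), furan (bought), oxane plus temporary carbocycle (key step), carbocycle opened.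

Key step: step 3

Assumption: the 1-phenylethyl group is taken to hold its C–H bond eclipsed with the C=O+ bond and its phenyl ring over one face of the allyl cation, which sends the furan to the other face; the enantiomer of 1-phenylethanol is chosen to give the (1R,2S,5R) adduct.
Numbering in names: oxane O1, C2 (quaternary carbon that carries the side chain), C5 (C–O, later C–Br), C6 (later CMe2). Cyclohexane as in limonene: C1 (C–CH3), C2 (C–O, later C–Br), C4 (side chain).

Step 1
Reactants: 1 1,1-dimethoxypropan-2-one; 2 1-phenylethanol (the enantiomer that delivers the (1R,2S,5R) adduct in step 3)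
Product: 3 1-methoxy-1-(1-phenylethoxy)propan-2-one (both epimers at the acetal carbon)
Conditions: CSA (cat.), excess 1, toluene, 60 °C, MeOH removed under reduced pressure
Reagents that add atoms: none
Why: Acid-catalysed transacetalisation driven by removal of methanol exchanges one methoxy group without breaking the C–O bond of the carbinol stereocentre, and the new acetal carbon is an epimer mixture that is erased on ionisation in step 3.

Step 2
Reactants: 3 1-methoxy-1-(1-phenylethoxy)propan-2-one
Product: 4 triethyl{[3-methoxy-3-(1-phenylethoxy)prop-1-en-2-yl]oxy}silane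
Conditions: TESOTf, Et3N, CH2Cl2, 0 °C
Reagents that add atoms: triethylsilyl triflate CC[Si](CC)(CC)OS(=O)(=O)C(F)(F)F
Why: Silyl enol ether formation by soft enolisation (silyl triflate plus amine) goes to the unhindered methyl side of the ketone and creates no stereocentre.

Step 3
Reactants: 4 triethyl{[3-methoxy-3-(1-phenylethoxy)prop-1-en-2-yl]oxy}silane; 5 2,5-dimethylfuran
Product: 7 (1R,2S,5R)-1,5-dimethyl-2-(1-phenylethoxy)-8-oxabicyclo[3.2.1]oct-6-en-3-one, via alkoxy-silyloxyallyl cation triflate 6 (not isolated)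
Conditions: TMSOTf (10 mol %), 5 (3 equiv), CH2Cl2, −95 °C to −78 °C
Reagents that add atoms: none
Why: The silyl triflate ionises the less hindered methoxy group of 4 to the W-shaped cation 6, whose CH2 terminus is attacked by one α-carbon of the furan and whose alkoxy-bearing terminus, now a silyl enol ether carbon, closes onto the furan oxocarbenium at the other α-carbon, after which loss of the silyl group leaves the ketone and regenerates silyl triflate. The closest known reaction type is the low-temperature (4+3) cycloaddition of furans with acetal-derived 1-alkoxy-2-silyloxyallyl cations that carry a 1-phenylethyl auxiliary, here only moved to 2,5-dimethylfuran. The two new bonds together close the seven-membered cycloheptenone ring and, through the furan oxygen, the six-membered oxan-4-one ring, in an intermolecular suprafacial 4π+2π mode through the compact (endo) arrangement. The two quaternary bridgeheads must be cis because both bonds form on one face of the planar furan, the alkoxy carbon ends equatorial and cis to the etheno bridge because a W-configured cation reacts through the compact arrangement, and the absolute sense comes from the auxiliary, whose phenyl ring covers one face of the cation. No regiochemical question arises because the diene is symmetric, substitution instead of ring closure is shut off because the attacked furan carbon bears methyl and cannot rearomatise, and ionisation of OMe rather than of the bulkier benzylic alkoxy group keeps the auxiliary on the cation.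

Step 4
Reactants: 7 (1R,2S,5R)-1,5-dimethyl-2-(1-phenylethoxy)-8-oxabicyclo[3.2.1]oct-6-en-3-one
Product: 9 (2R,4R,5R,6R)-2,6-bis(hydroxymethyl)-2,6-dimethyl-5-(1-phenylethoxy)oxan-4-ol, via secondary ozonide 8 (not isolated)
Conditions: O3, CH2Cl2, −78 °C; then NaBH4, MeOH, −78 °C to rt
Reagents that add atoms: ozone [O-][O+]=O
Why: Ozonolysis with reductive work-up cleaves only the strained etheno bridge and reduces ozonide and ketone in the same flask, hydride reaching C4 from the face of the ring oxygen so that the C4 carbinol, which is deleted in step 7, is drawn as the epimer cis to the two arms.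

Step 5
Reactants: 9 (2R,4R,5R,6R)-2,6-bis(hydroxymethyl)-2,6-dimethyl-5-(1-phenylethoxy)oxan-4-ol
Product: 10 (2R,4R,5R,6R)-2-[(tert-butyldiphenylsilyloxy)methyl]-6-(hydroxymethyl)-2,6-dimethyl-5-(1-phenylethoxy)oxan-4-ol
Conditions: TBDPSCl (1.0 equiv), imidazole, CH2Cl2–DMF, −20 °C to 0 °C
Reagents that add atoms: tert-butylchlorodiphenylsilane CC(C)(C)[Si](Cl)(c1ccccc1)c1ccccc1
Why: Sterically controlled monosilylation should take the primary alcohol on C2, flanked only by CH2, ahead of the one on C6, which is crowded by the cis 1-phenylethoxy group on C5, and ahead of the secondary C4 alcohol.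

Step 6
Reactants: 10 (2R,4R,5R,6R)-2-[(tert-butyldiphenylsilyloxy)methyl]-6-(hydroxymethyl)-2,6-dimethyl-5-(1-phenylethoxy)oxan-4-ol
Product: 11 bis(O-phenyl thionocarbonate) of 10 (on the C4 oxygen and on the CH2O arm of C6)
Conditions: PhOC(S)Cl, pyridine, DMAP (cat.), CH2Cl2, rt
Reagents that add atoms: O-phenyl chlorothionoformate S=C(Cl)Oc1ccccc1
Why: Acylation of the two remaining hydroxyl groups gives the thiocarbonyl precursors of a Barton–McCombie reaction under neutral conditions that avoid silyl migration and touch no stereocentre.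

Step 7
Reactants: 11 bis(O-phenyl thionocarbonate) of 10
Product: 12 (2R,5R)-2-[(tert-butyldiphenylsilyloxy)methyl]-2,6,6-trimethyl-5-(1-phenylethoxy)oxane
Conditions: Bu3SnH, AIBN, toluene, reflux
Reagents that add atoms: none
Why: A twofold Barton–McCombie deoxygenation turns C4 into CH2 and the C6 arm into the second methyl group in one operation, the β-alkoxy radicals involved do not fragment, and the C4 and C6 stereocentres disappear.

Step 8
Reactants: 12 (2R,5R)-2-[(tert-butyldiphenylsilyloxy)methyl]-2,6,6-trimethyl-5-(1-phenylethoxy)oxane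
Product: 13 (2R,5R)-2-[(tert-butyldiphenylsilyloxy)methyl]-2,6,6-trimethyloxan-5-ol
Conditions: H2 (1 atm), Pd(OH)2/C, EtOAc–EtOH, rt
Reagents that add atoms: none
Why: Hydrogenolysis of the benzylic ether removes the auxiliary by cleaving its own C–O bond, so the C5 configuration is kept and the silyl ether is untouched.

Step 9
Reactants: 13 (2R,5R)-2-[(tert-butyldiphenylsilyloxy)methyl]-2,6,6-trimethyloxan-5-ol
Product: 15 (2R,5S)-5-bromo-2-[(tert-butyldiphenylsilyloxy)methyl]-2,6,6-trimethyloxane, via alkoxyphosphonium bromide 14 (not isolated)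
Conditions: CBr4, P(n-Oct)3, toluene, 70 °C
Reagents that add atoms: tetrabromomethane BrC(Br)(Br)Br; tri-n-octylphosphine CCCCCCCCP(CCCCCCCC)CCCCCCCC (its atoms stay only in 14)
Why: In this Appel-type deoxybromination the alkoxyphosphonium bromide collapses by SN2, a pathway that holds even at neopentyl carbon because no free cation is formed, so the C5–O bond, axial in the chair that keeps the larger C2 arm equatorial, is replaced by equatorial bromine with inversion to 5S.

Step 10
Reactants: 15 (2R,5S)-5-bromo-2-[(tert-butyldiphenylsilyloxy)methyl]-2,6,6-trimethyloxane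
Product: 16 [(2R,5S)-5-bromo-2,6,6-trimethyloxan-2-yl]methanol
Conditions: TBAF, AcOH, THF, rt to 40 °C
Reagents that add atoms: none
Why: Fluoride desilylation buffered with acetic acid frees the primary alcohol without building up an alkoxide that could attack C5 across the ring from the face opposite to bromine.

Step 11
Reactants: 16 [(2R,5S)-5-bromo-2,6,6-trimethyloxan-2-yl]methanol
Product: 17 (2R,5S)-5-bromo-2,6,6-trimethyloxane-2-carbaldehyde
Conditions: Dess–Martin periodinane, CH2Cl2, rt
Reagents that add atoms: none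
Why: Dess–Martin oxidation stops at the aldehyde, which has no α-hydrogen and therefore cannot epimerise.

Step 12
Reactants: 17 (2R,5S)-5-bromo-2,6,6-trimethyloxane-2-carbaldehyde
Product: 18 (2R,5S)-5-bromo-2-[(E)-2-iodoethenyl]-2,6,6-trimethyloxane
Conditions: CrCl2, CHI3, THF–dioxane, 0 °C to rt
Reagents that add atoms: iodoform IC(I)I
Why: The Takai olefination gives the E-iodoalkene preferentially, most reliably with α-branched aldehydes, and divalent chromium leaves an unactivated secondary alkyl bromide alone.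

Step 13
Reactants: 19 (S)-(−)-limonene
Product: 20 (4S)-limonene 1,2-oxide (both epoxide diastereomers)
Conditions: mCPBA (1.0 equiv), CH2Cl2, 0 °C
Reagents that add atoms: 3-chloroperoxybenzoic acid OOC(=O)c1cccc(Cl)c1
Why: Prilezhaev epoxidation picks the more electron-rich trisubstituted ring alkene over the isopropenyl group, and the lack of facial selectivity does not matter because both epoxides are used in step 14.

Step 14
Reactants: 20 (4S)-limonene 1,2-oxide (both epoxide diastereomers)
Product: 21 (1R,2R,4S)-1-methyl-4-(prop-1-en-2-yl)cyclohexane-1,2-diol (both hydroxyl groups axial)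
Conditions: H2SO4 (cat.), H2O–THF, 0 °C to rt
Reagents that add atoms: water O
Why: In the acid-catalysed epoxide hydrolysis the Fürst–Plattner rule makes one epoxide open at C1 and the other at C2, each trans-diaxially, so both converge on the same diol with C1–OH cis to the C4 side chain.

Step 15
Reactants: 21 (1R,2R,4S)-1-methyl-4-(prop-1-en-2-yl)cyclohexane-1,2-diol
Product: 23 (1R,2R,4S)-1-methyl-4-(prop-1-en-2-yl)-1-(triethylsilyloxy)cyclohexan-2-ol, via bis-TES ether 22 (not isolated)
Conditions: TESOTf (2.5 equiv), 2,6-lutidine, CH2Cl2, 0 °C to rt; then MeOH, PPTS (cat.), 0 °C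
Reagents that add atoms: triethylsilyl triflate CC[Si](CC)(CC)OS(=O)(=O)C(F)(F)F
Why: Exhaustive silylation followed by mild acid methanolysis exploits the faster solvolysis of a secondary silyl ether compared with a tertiary one, which leaves only the tertiary oxygen masked and changes no stereocentre.

Step 16
Reactants: 23 (1R,2R,4S)-1-methyl-4-(prop-1-en-2-yl)-1-(triethylsilyloxy)cyclohexan-2-ol
Product: 25 {[(1R,2S,4S)-2-bromo-1-methyl-4-(prop-1-en-2-yl)cyclohexyl]oxy}triethylsilane, via alkoxyphosphonium bromide 24 (not isolated)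
Conditions: CBr4, P(n-Oct)3, toluene, 70 °C
Reagents that add atoms: tetrabromomethane BrC(Br)(Br)Br; tri-n-octylphosphine CCCCCCCCP(CCCCCCCC)CCCCCCCC (its atoms stay only in 24)
Why: Appel-type SN2 displacement replaces the axial C2 oxygen by equatorial bromine with inversion, which sets the cis relation of Br and C1–O, while the silyl group keeps the anti-periplanar tertiary oxygen from closing an epoxide.

Step 17
Reactants: 25 {[(1R,2S,4S)-2-bromo-1-methyl-4-(prop-1-en-2-yl)cyclohexyl]oxy}triethylsilane
Product: 27 1-[(1S,3S,4R)-3-bromo-4-methyl-4-(triethylsilyloxy)cyclohexyl]ethan-1-one, via secondary ozonide 26 (not isolated)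
Conditions: O3, CH2Cl2, −78 °C; then Me2S, −78 °C to rt
Reagents that add atoms: ozone [O-][O+]=O
Why: Ozonolysis of the only alkene gives the methyl ketone, whose equatorial acetyl group is the stable epimer at C4 so the stereocentre is safe.

Step 18
Reactants: 27 1-[(1S,3S,4R)-3-bromo-4-methyl-4-(triethylsilyloxy)cyclohexyl]ethan-1-one
Product: 29 pinacol (E)-2-[(1S,3S,4R)-3-bromo-4-methyl-4-(triethylsilyloxy)cyclohexyl]prop-1-en-1-ylboronate, via lithium alkoxide adduct 28 (not isolated)
Conditions: CH2(Bpin)2, lithium 2,2,6,6-tetramethylpiperidide, THF, 0 °C; then 27, −78 °C to rt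
Reagents that add atoms: bis(pinacolatoboryl)methane CC1(C)OB(CB2OC(C)(C)C(C)(C)O2)OC1(C)C
Why: In the boron–Wittig olefination the stabilised gem-diboryl carbanion adds to the ketone and syn B–O elimination follows, the E-alkene being favoured because the remaining boryl group avoids the cyclohexyl substituent.

Step 19
Reactants: 18 (2R,5S)-5-bromo-2-[(E)-2-iodoethenyl]-2,6,6-trimethyloxane; 29 pinacol (E)-2-[(1S,3S,4R)-3-bromo-4-methyl-4-(triethylsilyloxy)cyclohexyl]prop-1-en-1-ylboronate
Product: 30 triethylsilyl ether of the target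
Conditions: PdCl2(dppf) (5 mol %), K3PO4 (aq), THF, rt
Reagents that add atoms: none
Why: The Suzuki–Miyaura coupling of an alkenyl iodide with an alkenyl boronate keeps both alkene geometries, and zerovalent palladium with this ligand does not insert into unactivated secondary alkyl bromides at room temperature.

Step 20
Reactants: 30 triethylsilyl ether of the target
Product: 31 (1R,2S,4S)-2-bromo-4-{(2E,4E)-5-[(2R,5S)-5-bromo-2,6,6-trimethyloxan-2-yl]penta-2,4-dien-2-yl}-1-methylcyclohexan-1-ol
Conditions: TBAF, AcOH, THF, 0 °C to rt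
Reagents that add atoms: none
Why: Buffered fluoride desilylation avoids the acid that would ionise the tertiary dienylic ether at C2 of the oxane, and the cis-bromohydrin that is freed cannot close an epoxide.

Compound list
1 | 1,1-dimethoxypropan-2-one | CC(=O)C(OC)OC | starting material
2 | 1-phenylethanol (one enantiomer; configuration of the auxiliary not encoded in the SMILES, here or in the compounds that carry it) | CC(O)c1ccccc1 | starting material
3 | 1-methoxy-1-(1-phenylethoxy)propan-2-one (both acetal epimers) | CC(=O)C(OC)OC(C)c1ccccc1 | intermediate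
4 | triethyl{[3-methoxy-3-(1-phenylethoxy)prop-1-en-2-yl]oxy}silane | C=C(O[Si](CC)(CC)CC)C(OC)OC(C)c1ccccc1 | intermediate
5 | 2,5-dimethylfuran | Cc1ccc(C)o1 | starting material
6 | 1-(1-phenylethoxy)-2-(triethylsilyloxy)allyl cation triflate | C=C(O[Si](CC)(CC)CC)C=[O+]C(C)c1ccccc1.[O-]S(=O)(=O)C(F)(F)F | intermediate
7 | (1R,2S,5R)-1,5-dimethyl-2-(1-phenylethoxy)-8-oxabicyclo[3.2.1]oct-6-en-3-one | C[C@]12CC(=O)[C@@H](OC(C)c3ccccc3)[C@](C)(O1)C=C2 | intermediate
8 | secondary ozonide of 7 (1,2,4-trioxolane in place of the etheno bridge) | C[C@]12CC(=O)[C@@H](OC(C)c3ccccc3)[C@](C)(O1)C1OOC2O1 | intermediate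
9 | (2R,4R,5R,6R)-2,6-bis(hydroxymethyl)-2,6-dimethyl-5-(1-phenylethoxy)oxan-4-ol | C[C@]1(CO)C[C@@H](O)[C@@H](OC(C)c2ccccc2)[C@@](C)(CO)O1 | intermediate
10 | (2R,4R,5R,6R)-2-[(tert-butyldiphenylsilyloxy)methyl]-6-(hydroxymethyl)-2,6-dimethyl-5-(1-phenylethoxy)oxan-4-ol | C[C@]1(CO[Si](c2ccccc2)(c2ccccc2)C(C)(C)C)C[C@@H](O)[C@@H](OC(C)c2ccccc2)[C@@](C)(CO)O1 | intermediate
11 | bis(O-phenyl thionocarbonate) of 10 | C[C@]1(CO[Si](c2ccccc2)(c2ccccc2)C(C)(C)C)C[C@@H](OC(=S)Oc2ccccc2)[C@@H](OC(C)c2ccccc2)[C@@](C)(COC(=S)Oc2ccccc2)O1 | intermediate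
12 | (2R,5R)-2-[(tert-butyldiphenylsilyloxy)methyl]-2,6,6-trimethyl-5-(1-phenylethoxy)oxane | C[C@]1(CO[Si](c2ccccc2)(c2ccccc2)C(C)(C)C)CC[C@@H](OC(C)c2ccccc2)C(C)(C)O1 | intermediate
13 | (2R,5R)-2-[(tert-butyldiphenylsilyloxy)methyl]-2,6,6-trimethyloxan-5-ol | C[C@]1(CO[Si](c2ccccc2)(c2ccccc2)C(C)(C)C)CC[C@@H](O)C(C)(C)O1 | intermediate
14 | tri-n-octylphosphonium ether of 13, bromide salt | C[C@]1(CO[Si](c2ccccc2)(c2ccccc2)C(C)(C)C)CC[C@@H](O[P+](CCCCCCCC)(CCCCCCCC)CCCCCCCC)C(C)(C)O1.[Br-] | intermediate
15 | (2R,5S)-5-bromo-2-[(tert-butyldiphenylsilyloxy)methyl]-2,6,6-trimethyloxane | C[C@]1(CO[Si](c2ccccc2)(c2ccccc2)C(C)(C)C)CC[C@H](Br)C(C)(C)O1 | intermediate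
16 | [(2R,5S)-5-bromo-2,6,6-trimethyloxan-2-yl]methanol | C[C@]1(CO)CC[C@H](Br)C(C)(C)O1 | intermediate
17 | (2R,5S)-5-bromo-2,6,6-trimethyloxane-2-carbaldehyde | C[C@]1(C=O)CC[C@H](Br)C(C)(C)O1 | intermediate
18 | (2R,5S)-5-bromo-2-[(E)-2-iodoethenyl]-2,6,6-trimethyloxane | C[C@]1(/C=C/I)CC[C@H](Br)C(C)(C)O1 | intermediate
19 | (S)-(−)-limonene | C=C(C)[C@H]1CCC(C)=CC1 | starting material
20 | (4S)-limonene 1,2-oxide (both epoxide diastereomers) | C=C(C)[C@H]1CCC2(C)OC2C1 | intermediate
21 | (1R,2R,4S)-1-methyl-4-(prop-1-en-2-yl)cyclohexane-1,2-diol | C=C(C)[C@H]1CC[C@@](C)(O)[C@H](O)C1 | intermediate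
22 | bis(triethylsilyl) ether of 21 | C=C(C)[C@H]1CC[C@@](C)(O[Si](CC)(CC)CC)[C@H](O[Si](CC)(CC)CC)C1 | intermediate
23 | (1R,2R,4S)-1-methyl-4-(prop-1-en-2-yl)-1-(triethylsilyloxy)cyclohexan-2-ol | C=C(C)[C@H]1CC[C@@](C)(O[Si](CC)(CC)CC)[C@H](O)C1 | intermediate
24 | tri-n-octylphosphonium ether of 23, bromide salt | C=C(C)[C@H]1CC[C@@](C)(O[Si](CC)(CC)CC)[C@H](O[P+](CCCCCCCC)(CCCCCCCC)CCCCCCCC)C1.[Br-] | intermediate
25 | {[(1R,2S,4S)-2-bromo-1-methyl-4-(prop-1-en-2-yl)cyclohexyl]oxy}triethylsilane | C=C(C)[C@H]1CC[C@@](C)(O[Si](CC)(CC)CC)[C@@H](Br)C1 | intermediate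
26 | secondary ozonide of 25 (3-methyl-1,2,4-trioxolan-3-yl group on C4) | CC1(OCOO1)[C@H]1CC[C@@](C)(O[Si](CC)(CC)CC)[C@@H](Br)C1 | intermediate
27 | 1-[(1S,3S,4R)-3-bromo-4-methyl-4-(triethylsilyloxy)cyclohexyl]ethan-1-one | CC(=O)[C@H]1CC[C@@](C)(O[Si](CC)(CC)CC)[C@@H](Br)C1 | intermediate
28 | lithium alkoxide from addition of the gem-diboryl carbanion to 27 | CC([O-])(C(B1OC(C)(C)C(C)(C)O1)B1OC(C)(C)C(C)(C)O1)[C@H]1CC[C@@](C)(O[Si](CC)(CC)CC)[C@@H](Br)C1.[Li+] | intermediate
29 | pinacol (E)-2-[(1S,3S,4R)-3-bromo-4-methyl-4-(triethylsilyloxy)cyclohexyl]prop-1-en-1-ylboronate | C/C(=C\B1OC(C)(C)C(C)(C)O1)[C@H]1CC[C@@](C)(O[Si](CC)(CC)CC)[C@@H](Br)C1 | intermediate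
30 | triethylsilyl ether of the target | C/C(=C\C=C\[C@@]1(C)CC[C@H](Br)C(C)(C)O1)[C@H]1CC[C@@](C)(O[Si](CC)(CC)CC)[C@@H](Br)C1 | intermediate
31 | (1R,2S,4S)-2-bromo-4-{(2E,4E)-5-[(2R,5S)-5-bromo-2,6,6-trimethyloxan-2-yl]penta-2,4-dien-2-yl}-1-methylcyclohexan-1-ol | C/C(=C\C=C\[C@@]1(C)CC[C@H](Br)C(C)(C)O1)[C@H]1CC[C@@](C)(O)[C@@H](Br)C1 | target

Total number of steps: 20. Longest linear sequence: 14 steps (steps 1 to 12, then 19 and 20).

Steps most likely to fail

**Step 9.** SN2 attack at C5 is slowed by the fully substituted C6 next to it. Three processes may outrun substitution: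
- ionisation of the activated C–O bond with help from the ring oxygen, which contracts the ring;
- shift of the anti-periplanar C6 methyl group;
- E2 loss toward C4.

The fallback sets out from 13 and comes back at 15. It makes the C–Br bond on an sp2 carbon and sets the stereocentre by hydrogen delivery instead of substitution. Dess–Martin oxidation of 13 gives the oxan-5-one F1, and hydrazine hydrate gives the hydrazone F2. The Barton vinyl bromide synthesis (Br2, 2-tert-butyl-1,1,3,3-tetramethylguanidine) then gives a single vinyl bromide F3, because only C4 carries hydrogen. Hydrogen-atom-transfer hydrogenation (Mn(dpm)3, PhSiH3, t-BuOOH, i-PrOH) is known to keep vinylic halogen. It should deliver the second hydrogen to the C5 radical from the face away from the axial C6 methyl group and so leave bromine equatorial as in 15.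

**Step 16.** E2 loss of the activated axial oxygen toward C3, together with slow SN2 attack beside the fully substituted C1, may erode the substitution. The fallback sets out from 21 and comes back at 27. It uses one ring both to activate C2–O and to mask C1–O:
- Ozonolysis of 21 (O3, then Me2S) gives the keto diol F4.
- SOCl2 and pyridine give the cyclic sulfite F5, and RuCl3 (cat.) with NaIO4 gives the cyclic sulfate F6.
- LiBr in THF opens the sulfate at the secondary carbon with inversion to the lithium bromo sulfate F7.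
- Dilute H2SO4 in wet THF hydrolyses this by S–O cleavage to the bromohydrin ketone F8.
- TESOTf and 2,6-lutidine convert F8 into 27.

**Step 5.** Site selectivity between the two neopentylic primary alcohols may be poor, and the silyl group may migrate between the two neighbouring arms. The fallback sets out from 7 and comes back at 13. It recognises the C6 arm through its 1,3-relation to the C5 oxygen instead of through sterics:
- LiBH(s-Bu)3 reduces 7 to the axial bicyclic alcohol F9, phenyl chlorothionoformate gives the thionocarbonate F10, and Bu3SnH with AIBN gives the 3-deoxy bicycle F11.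
- Ozonolysis with NaBH4 work-up gives the diol F12, and hydrogenolysis over Pd(OH)2/C gives the triol F13.
- Only the C5 hydroxyl and the C6 hydroxymethyl group can share a six-membered ring, so 2,2-dimethoxypropane with PPTS gives the 1,3-dioxane F14 and leaves the C2 arm free for silylation to the silyl ether F15.
- Aqueous acetic acid frees the diol F16, whose primary hydroxyl is acylated first to the mono-thionocarbonate F17.
- Bu3SnH with AIBN then delivers 13.

Further compounds
F1 | step 9 | (2R)-2-[(tert-butyldiphenylsilyloxy)methyl]-2,6,6-trimethyloxan-5-one | C[C@]1(CO[Si](c2ccccc2)(c2ccccc2)C(C)(C)C)CCC(=O)C(C)(C)O1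
F2 | step 9 | hydrazone of F1 | C[C@]1(CO[Si](c2ccccc2)(c2ccccc2)C(C)(C)C)CCC(=NN)C(C)(C)O1
F3 | step 9 | (2R)-5-bromo-2-[(tert-butyldiphenylsilyloxy)methyl]-2,6,6-trimethyl-3,6-dihydro-2H-pyran | C[C@]1(CO[Si](c2ccccc2)(c2ccccc2)C(C)(C)C)CC=C(Br)C(C)(C)O1
F4 | step 16 | 1-[(1S,3R,4R)-3,4-dihydroxy-4-methylcyclohexyl]ethan-1-one | CC(=O)[C@H]1CC[C@@](C)(O)[C@H](O)C1
F5 | step 16 | cyclic sulfite of F4 | CC(=O)[C@H]1CC[C@@]2(C)OS(=O)O[C@@H]2C1
F6 | step 16 | cyclic sulfate of F4 | CC(=O)[C@H]1CC[C@@]2(C)OS(=O)(=O)O[C@@H]2C1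
F7 | step 16 | lithium (1R,2S,4S)-4-acetyl-2-bromo-1-methylcyclohexyl sulfate | CC(=O)[C@H]1CC[C@@](C)(OS(=O)(=O)[O-])[C@@H](Br)C1.[Li+]
F8 | step 16 | 1-[(1S,3S,4R)-3-bromo-4-hydroxy-4-methylcyclohexyl]ethan-1-one | CC(=O)[C@H]1CC[C@@](C)(O)[C@@H](Br)C1
F9 | step 5 | axial C3 alcohol from 7 (hydroxyl cis to the alkoxy group and the etheno bridge) | C[C@]12C[C@@H](O)[C@@H](OC(C)c3ccccc3)[C@](C)(O1)C=C2
F10 | step 5 | O-phenyl thionocarbonate of F9 | C[C@]12C[C@@H](OC(=S)Oc3ccccc3)[C@@H](OC(C)c3ccccc3)[C@](C)(O1)C=C2
F11 | step 5 | 1,5-dimethyl-2-(1-phenylethoxy)-8-oxabicyclo[3.2.1]oct-6-ene (ring configuration as in 7) | C[C@]12CC[C@@H](OC(C)c3ccccc3)[C@](C)(O1)C=C2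
F12 | step 5 | 2,6-bis(hydroxymethyl)-2,6-dimethyl-5-(1-phenylethoxy)oxane (arms and alkoxy group all cis) | C[C@]1(CO)CC[C@@H](OC(C)c2ccccc2)[C@@](C)(CO)O1
F13 | step 5 | 2,6-bis(hydroxymethyl)-2,6-dimethyloxan-5-ol (arms and hydroxyl all cis) | C[C@]1(CO)CC[C@@H](O)[C@@](C)(CO)O1
F14 | step 5 | acetonide of F13 across the C5 oxygen and the C6 arm (cis-fused 1,3-dioxane) | C[C@]1(CO)CC[C@H]2OC(C)(C)OC[C@@]2(C)O1
F15 | step 5 | tert-butyldiphenylsilyl ether of F14 | C[C@]1(CO[Si](c3ccccc3)(c3ccccc3)C(C)(C)C)CC[C@H]2OC(C)(C)OC[C@@]2(C)O1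
F16 | step 5 | 2-[(tert-butyldiphenylsilyloxy)methyl]-6-(hydroxymethyl)-2,6-dimethyloxan-5-ol | C[C@]1(CO[Si](c2ccccc2)(c2ccccc2)C(C)(C)C)CC[C@@H](O)[C@@](C)(CO)O1
F17 | step 5 | O-phenyl thionocarbonate of F16 on the primary oxygen | C[C@]1(CO[Si](c2ccccc2)(c2ccccc2)C(C)(C)C)CC[C@@H](O)[C@@](C)(COC(=S)Oc2ccccc2)O1
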